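3.10 is the number I carry through this flask: the selectivity factor s, the logarithm of the share of left-handed substrate still there divided by the same logarithm for right-handed substrate, each hand counted from the half of the charge it starts with.

| setting | Saturday's | Monday's | flask |
|---|---|---|---|
| left-handed substrate | 12 mM | 27 mM | 18 mM |
| right-handed substrate | 12 mM | 27 mM | 18 mM |
| gas | 11 mM (held) | 11 mM (held) | 11 mM (held) |
| remark | run made earlier | run made earlier |  |
| time |  |  | 12 h |

- Saturday's (time / h: right-handed substrate / %, left-handed substrate / %, left-handed product / %): 1.00: 43.8, 33.1, 16.5; 3.00: 30.4, 11.2, 39.1; 5.00: 19.8, 3.5, 46.4; 8.00: 10.6, 0.4, 49.7; 12.0: 4.1, 0.1, 49.9; 15.0: 2.3, 0, 50.8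
- Monday's (time / h: right-handed substrate / %, left-handed substrate / %, left-handed product / %): 1.00: 45.3, 36.3, 13.9; 3.00: 33.8, 13.4, 35.0; 5.00: 23.4, 4.5, 45.3; 8.00: 13.3, 0.9, 49.0; 12.0: 5.5, 0.2, 50.0; 15.0: 2.6, 0, 50.6

(each reading ± 0.5 percentage points)

- reagent is single-handed; left-handed substrate and right-handed substrate are mirror images of each other, charged as a racemate, each of them at the stated concentration
- at the start none of reagent is dissolved
- what was read earlier has a scatter of 0.5 percentage points, one standard deviation
- on the list of suspects stand: reagent + left-handed substrate -> left-handed product; reagent + right-handed substrate -> right-handed product; reagent -> decomposition product; gas <-> reagent; 2 reagent -> homo dimer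
- the handed part of reagent does not stay in what it makes, so the products of the two hands are mirror images too

- whether the excess of right-handed substrate over left-handed substrate among what is left of the two reaches 95% by 12 h (yes / no)
- the highest excess of right-handed substrate over left-handed substrate among what is left of the two up to 12 h

I take s as the mean of 4 values, read at 3.00 h and 5.00 h in both runs, and they spread from 2.87 to 3.36. My first doubt is that the excess can't be read directly late on, since Saturday's left-handed substrate at 12.0 h reads 0.1%, under the scatter of 0.5 percentage points. But s gets round that. When right-handed substrate falls by one power of ten, left-handed substrate falls by s powers, so their ratio falls by s minus one powers. An excess of 95.0% means a ratio of 0.0256, which is 1.59 powers of ten down, so right-handed substrate must come down to 8.76% of the charge.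

Will it get there? The flask's 18 mM is the geometric mean of the two runs' charges, 18.0 mM, so in logarithms it stands midway, and the geometric mean of their right-handed readings at 12 h is 4.75%. That midpoint may be doubted, but Monday's 5.5%, the higher reading, is itself lower than 8.76%. From the midpoint I reckon a final excess of 98.6%, and with s at 2.87, 97.6%.

The forecast says yes and 98.4%, 0.20 points apart from mine, with “still rising at 12 h, so the maximum falls at the end”.

The flask gives yes and 98.6%.

    reagent + left-handed substrate → left-handed product (k = 1.40 L mol⁻¹ min⁻¹)
    reagent + right-handed substrate → right-handed product (k = 0.450 L mol⁻¹ min⁻¹)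
    reagent → decomposition product (k = 4.20 × 10⁻⁵ min⁻¹)
    gas ⇌ reagent, rate k4*(csat - [reagent]) (kL = 0.0380 min⁻¹)
    2 reagent → homo dimer (k = 0.780 L mol⁻¹ min⁻¹)

The excess reaches 95.0% at 9.20 h, with 8.82% of right-handed substrate left, where I had reckoned 8.76%. At the 4.79% of right-handed substrate standing at 12.0 h, the answer turns to no with s under 2.56. On Monday's run, the right-handed reading of 13.3% at 8.00 h gives through s a left-handed substrate of 0.824%, and the reading there is 0.9%.

All runs come from a simulation on assumed constants, noise included.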